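**Retrosynthetic overview**
1. Target 13 ⇒ diene 11 ⇒ chromanol 8. In ring C4a–C5–C6–C7–C8–C8a, O1 (on C8a) and the C5 carbonyl are 1,3-related across the C4a=C8a bond. This vinylogous ester is the hydrolysed Birch product of a resorcinol diether, so the ring is carried as the benzene ring of a 5-methoxychroman and unmasked last.
2. 8 ⇒ 7: the C4 carbinol comes from cis-selective hydride reduction of the chroman-4-one.
3. 7 ⇒ 3 + 5: the C2–chain bond and the C2 stereocentre come from copper-catalysed enantioselective 1,4-addition of heptadecylmagnesium bromide to 5-methoxychromone.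
4. 3 ⇒ 1: the pyranone ring is closed from 2'-hydroxy-6'-methoxyacetophenone through an enaminone.
5. Ring order: benzene ring bought in 1, pyranone ring closed in step 2, no later ring closure; the carbocycle is revealed by dearomatization in step 6.

Key step: step 4

Assumption: one antipode of the ferrocenyl diphosphine in step 4 is taken to direct the alkyl group to the Si face of C2 (giving 2S); a run on a test scale settles which one.

**Route**

Step 1
Reactants: 1 2'-hydroxy-6'-methoxyacetophenone
Product: 2 (E)-3-(dimethylamino)-1-(2-hydroxy-6-methoxyphenyl)prop-2-en-1-one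
Conditions: DMF dimethyl acetal (2 equiv), toluene, 100 °C
Reagents that add atoms: N,N-dimethylformamide dimethyl acetal, COC(OC)N(C)C
Why: Condensation of the acidic methyl ketone with the amide acetal (enaminone formation) is the standard entry to chromone precursors and leaves the hydrogen-bonded phenol free.

Step 2
Reactants: 2 (E)-3-(dimethylamino)-1-(2-hydroxy-6-methoxyphenyl)prop-2-en-1-one
Product: 3 5-methoxy-4H-chromen-4-one
Conditions: conc. aq. HCl, CH2Cl2, rt to 40 °C
Reagents that add atoms: none
Why: Under acid the phenol adds to the β-carbon of the vinylogous amide (6-endo oxa-Michael addition) and dimethylamine is expelled, the usual enaminone-to-chromone cyclization, to which the aryl methyl ether is inert.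

Step 3
Reactants: 4 1-bromoheptadecane
Product: 5 heptadecylmagnesium bromide
Conditions: Mg turnings (I2 activation), Et2O, reflux, slow addition of 4; titrate before use
Reagents that add atoms: magnesium, [Mg]
Why: Insertion of magnesium into a primary alkyl bromide (Grignard formation) is reliable; slow addition limits Wurtz coupling, and an ethereal, THF-free reagent suits the copper catalyst.

Step 4
Reactants: 3 5-methoxy-4H-chromen-4-one; 5 heptadecylmagnesium bromide
Product: 7 (S)-2-heptadecyl-5-methoxychroman-4-one, via bromomagnesium enolate 6 (not isolated)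
Conditions: CuBr·SMe2 (5 mol %), 1-[2-(dicyclohexylphosphino)ferrocenyl]ethyldiphenylphosphine (rev-Josiphos, 6 mol %) in the antipode that leads to the 2S product, CH2Cl2, −78 °C; 5 (1.5 equiv, Et2O) added over 2 h; MeOH then sat. aq. NH4Cl at −78 °C
Reagents that add atoms: none
Why: Transmetalation of 5 to the diphosphine-bound monovalent copper gives a chiral alkylcopper species that binds the C2=C3 bond of the magnesium-activated chromone, passes through a trivalent copper σ-complex at C2 and reductively eliminates to form the C2–chain bond and enolate 6, which is protonated on quench. The closest known reaction is the copper-catalysed asymmetric conjugate addition of alkyl Grignard reagents to chromones and related cyclic enones. No ring is closed, since the pyranone ring is already in place. The C2 stereocentre is set by the chiral diphosphine on copper, which delivers the alkyl group to the Si face of C2 and so gives 2S. The step needs 1,4- over 1,2-addition and a catalysed pathway faster than the racemic background, which low temperature, slow Grignard addition and the flat, unhindered C2–H enone should secure. It also needs the enolate not to open by retro-oxa-Michael reaction, which the cold quench should prevent.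

Step 5
Reactants: 7 (S)-2-heptadecyl-5-methoxychroman-4-one
Product: 8 (2S,4R)-2-heptadecyl-5-methoxychroman-4-ol (2,4-cis)
Conditions: NaBH4, THF/MeOH, 0 °C to rt
Reagents that add atoms: none
Why: In the half-chair with the C2 chain equatorial, borohydride should add to C4 along the axial trajectory, syn to the axial C2–H, which places the hydroxyl pseudo-equatorial and cis to the chain (4R), as is usual for borohydride reduction of 2-substituted chroman-4-ones.

Step 6
Reactants: 8 (2S,4R)-2-heptadecyl-5-methoxychroman-4-ol
Product: 11 (2S,4R)-2-heptadecyl-5-methoxy-3,4,4a,7-tetrahydro-2H-chromen-4-ol (C4a epimers), via lithium alkoxide 9 (not isolated), via lithium dienyl alkoxide 10 (not isolated)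
Conditions: n-BuLi (1.05 equiv), THF, −78 °C; then NH3 (l), Li (10 equiv), t-BuOH (5 equiv), −78 → −33 °C; isoprene, then solid NH4Cl
Reagents that add atoms: none
Why: In this Birch reduction the preformed alkoxide cannot depart as oxide, so the benzylic C4–O bond should survive while the 2-alkylresorcinol diether ring takes up two electrons and two protons at C4a and C7 (the positions that leave both oxygen substituents on double bonds), as known for 2-alkyl-1,3-dialkoxybenzenes; C2 and C4 are untouched and the new C4a centre is erased in step 7.

Step 7
Reactants: 11 (2S,4R)-2-heptadecyl-5-methoxy-3,4,4a,7-tetrahydro-2H-chromen-4-ol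
Product: 13 (2S,4R)-2-heptadecyl-4-hydroxy-2,3,4,6,7,8-hexahydro-5H-chromen-5-one (target), via nonconjugated ketone 12 (not isolated)
Conditions: oxalic acid (0.5 M aq.), THF, 0 °C to rt
Reagents that add atoms: water, O
Why: Mild acid should hydrolyse the methyl enol ether (protonation at C6, hemiketal, loss of methanol) to the C5 ketone, after which the ring enol ether C8=C8a, now β,γ to the ketone, should move into conjugation as C4a=C8a through the dienol, driven by formation of the vinylogous ester (enol ether hydrolysis followed by β,γ to α,β isomerization), with C2 and C4 not involved.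

**Compound list**
1 | 2'-hydroxy-6'-methoxyacetophenone | CC(=O)c1c(O)cccc1OC | starting material
2 | (E)-3-(dimethylamino)-1-(2-hydroxy-6-methoxyphenyl)prop-2-en-1-one | CN(C)/C=C/C(=O)c1c(O)cccc1OC | intermediate
3 | 5-methoxy-4H-chromen-4-one | COc1cccc2occc(=O)c12 | intermediate
4 | 1-bromoheptadecane | CCCCCCCCCCCCCCCCCBr | starting material
5 | heptadecylmagnesium bromide | CCCCCCCCCCCCCCCCC[Mg]Br | intermediate
6 | bromomagnesium (S)-2-heptadecyl-5-methoxy-2H-chromen-4-olate | CCCCCCCCCCCCCCCCC[C@H]1C=C(O[Mg]Br)c2c(OC)cccc2O1 | intermediate (not isolated)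
7 | (S)-2-heptadecyl-5-methoxychroman-4-one | CCCCCCCCCCCCCCCCC[C@H]1CC(=O)c2c(OC)cccc2O1 | intermediate
8 | (2S,4R)-2-heptadecyl-5-methoxychroman-4-ol | CCCCCCCCCCCCCCCCC[C@H]1C[C@@H](O)c2c(OC)cccc2O1 | intermediate
9 | lithium (2S,4R)-2-heptadecyl-5-methoxychroman-4-olate | CCCCCCCCCCCCCCCCC[C@H]1C[C@@H]([O-])c2c(OC)cccc2O1.[Li+] | intermediate (not isolated)
10 | lithium (2S,4R)-2-heptadecyl-5-methoxy-3,4,4a,7-tetrahydro-2H-chromen-4-olate (C4a epimers) | CCCCCCCCCCCCCCCCC[C@H]1C[C@@H]([O-])C2C(OC)=CCC=C2O1.[Li+] | intermediate (not isolated)
11 | (2S,4R)-2-heptadecyl-5-methoxy-3,4,4a,7-tetrahydro-2H-chromen-4-ol (C4a epimers) | CCCCCCCCCCCCCCCCC[C@H]1C[C@@H](O)C2C(OC)=CCC=C2O1 | intermediate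
12 | (2S,4R)-2-heptadecyl-4-hydroxy-2,3,4,4a,6,7-hexahydro-5H-chromen-5-one (C4a epimers) | CCCCCCCCCCCCCCCCC[C@H]1C[C@@H](O)C2C(=O)CCC=C2O1 | intermediate (not isolated)
13 | (2S,4R)-2-heptadecyl-4-hydroxy-2,3,4,6,7,8-hexahydro-5H-chromen-5-one | CCCCCCCCCCCCCCCCC[C@H]1C[C@@H](O)C2=C(CCCC2=O)O1 | target

**Step count**
Total: 7 steps. Longest linear sequence: 6 steps (steps 1, 2, 4, 5, 6, 7).

**Steps most likely to fail**

1. Step 6. The small equilibrium share of free benzylic alcohol may undergo reductive C4–O cleavage, electron transfer to the electron-rich, alkoxide-bearing ring may stall, or an aryl–oxygen bond may be cut. The fallback sets out from 7 and dearomatizes before any C4 carbinol exists. Aryl ketones are reduced in the ring at the ipso and para carbons, here C4a and C7, by K (2.2 equiv) in NH3/THF with one equivalent of t-BuOH at −78 °C. Exchange of the cross-conjugated dienolate with LiBr and protonation at C4a with NH4Cl should give (2S)-2-heptadecyl-5-methoxy-2,3,4a,7-tetrahydro-4H-chromen-4-one F1. Reduction of the C4 ketone with NaBH4 in MeOH/THF at −40 °C, with C5 still masked as its methyl enol ether, should give 11, where the route is rejoined. Hydride delivery trans to the C2 chain is expected but would have to be confirmed.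

2. Step 4. Enantioselectivity may erode through uncatalysed background addition (possibly helped by magnesium chelation between the C4 carbonyl and the 5-methoxy group) or through reversible ring opening of the enolate. 1,2-Addition may compete, and the long-chain Grignard reagent may precipitate at −78 °C. The fallback sets out from 1 and sets C2 by hydrogen delivery instead of C–C bond formation. Claisen condensation of 1 with ethyl octadecanoate (NaH, THF, reflux) should give 1-(2-hydroxy-6-methoxyphenyl)icosane-1,3-dione F2. Cyclodehydration (cat. H2SO4, AcOH, 80 °C) should give 2-heptadecyl-5-methoxy-4H-chromen-4-one F3. Enantioselective hydrogenation of this 2-alkylchromone should reduce C2=C3 and C4=O from one face and give the cis-chromanol 8 directly, where the route is rejoined. The hydrogenation would use Ru(cod)(2-methylallyl)2, the carbene from 1,3-bis[(S)-1-(naphthalen-1-yl)ethyl]-4,5-dihydroimidazolium tetrafluoroborate and KOtBu, and H2 under pressure in hexane, with the antipode of the carbene precursor that leads to (2S,4R).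

3. Step 7. Acid may ionize the allylic C4 hydroxyl, leading to epimerization or elimination towards the 2H-pyran. Ketone 12 may dehydrate before conjugation, or the ring enol ether may open by hydrolysis. The fallback sets out from 11 and masks the hydroxyl as a less basic silyl ether before the acid step. TBSCl and imidazole in DMF should give tert-butyl{[(2S,4R)-2-heptadecyl-5-methoxy-3,4,4a,7-tetrahydro-2H-chromen-4-yl]oxy}dimethylsilane F4. The same oxalic acid hydrolysis and conjugation should give (2S,4R)-4-[(tert-butyldimethylsilyl)oxy]-2-heptadecyl-2,3,4,6,7,8-hexahydro-5H-chromen-5-one F5. HF·pyridine in THF/pyridine at 0 °C should then release 13 under nearly neutral conditions.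

**Further compounds**
F1 | step 6 | (2S)-2-heptadecyl-5-methoxy-2,3,4a,7-tetrahydro-4H-chromen-4-one | CCCCCCCCCCCCCCCCC[C@H]1CC(=O)C2C(OC)=CCC=C2O1
F2 | step 4 | 1-(2-hydroxy-6-methoxyphenyl)icosane-1,3-dione | CCCCCCCCCCCCCCCCCC(=O)CC(=O)c1c(O)cccc1OC
F3 | step 4 | 2-heptadecyl-5-methoxy-4H-chromen-4-one | CCCCCCCCCCCCCCCCCc1cc(=O)c2c(OC)cccc2o1
F4 | step 7 | tert-butyl{[(2S,4R)-2-heptadecyl-5-methoxy-3,4,4a,7-tetrahydro-2H-chromen-4-yl]oxy}dimethylsilane | CCCCCCCCCCCCCCCCC[C@H]1C[C@@H](O[Si](C)(C)C(C)(C)C)C2C(OC)=CCC=C2O1
F5 | step 7 | (2S,4R)-4-[(tert-butyldimethylsilyl)oxy]-2-heptadecyl-2,3,4,6,7,8-hexahydro-5H-chromen-5-one | CCCCCCCCCCCCCCCCC[C@H]1C[C@@H](O[Si](C)(C)C(C)(C)C)C2=C(CCCC2=O)O1
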